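**Strategy.** The target is a tetramer (units 2, 1, 3, 4). The last skeletal bond made joins C4 of unit 2 to C6 of unit 1. This bond lies cis to O3 on ring C of unit 2. C6 is the only unsubstituted ring A carbon next to O5 of unit 1. An O3–Si(iPr)2–O5 bridge therefore dictates face and site at once. One Lewis-acid operation ionises C4, closes a temporary seven-membered ring, forms the bond and sets the C4 stereocentre. The precursor is the benzylated trimer 1–3–4, silylated at O5 by a 4β-(2-ethoxyethoxy)epicatechin. Bromine caps on C8 of units 2 and 4 silence rival nucleophilic sites.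

Key step: step 19

Remarks on the chemistry
- α is the face of a ring C that carries its 2-aryl group, and in the epi series also O3. β is the opposite face. All four units have the 2R,3R (2,3-cis) arrangement.
- Unit 1 is 2,3-cis-3,4-cis. A 2,3-trans dihydroflavonol such as (+)-aromadendrin would carry its trans C2/C3 relation into the product. The C4 ketone of unit 1 is therefore made from (−)-epiafzelechin, and O5 is singled out afterwards through its peri relation to that ketone.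
- The 4β→6 bond between units 3 and 4 needs C8 of unit 4 blocked. Bromine blocks it and stays until the final hydrogenolysis. Iodine on C8 of unit 3 is the more reactive halogen and serves for selective metalation.
- Assumption: (−)-epiafzelechin is bought as the isolated natural product.

Step 1
Reactants: 1 (−)-epicatechin
Product: 2 5,7,3',4'-tetra-O-benzyl-(−)-epicatechin (3-OH free)
Conditions: BnBr (4.4 equiv), K2CO3, DMF, 0 °C → rt, under argon
Reagents that add atoms: benzyl bromide, BrCc1ccccc1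
Why: Williamson ether synthesis: K2CO3 ionises only the four phenols, so the secondary 3-OH stays free, and the mild base under argon leaves C2 and C3 untouched.

Step 2
Reactants: 2 5,7,3',4'-tetra-O-benzyl-(−)-epicatechin
Product: 3 3,5,7,3',4'-penta-O-benzyl-(−)-epicatechin
Conditions: NaH, BnBr, Bu4NI (cat.), THF, 0 °C → rt
Reagents that add atoms: benzyl bromide, BrCc1ccccc1
Why: Williamson ether synthesis on the sodium alkoxide of the last free hydroxyl; with all phenols capped, ring C cannot open, so the 2,3-cis configuration is kept.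

Step 3
Reactants: 3 3,5,7,3',4'-penta-O-benzyl-(−)-epicatechin
Product: 4 8-bromo-3,5,7,3',4'-penta-O-benzylepicatechin (unit 4 nucleophile)
Conditions: NBS (1.0 equiv), CH2Cl2, −78 → 0 °C
Reagents that add atoms: N-bromosuccinimide, O=C1CCC(=O)N1Br
Why: Electrophilic aromatic bromination: ring A is the most electron-rich ring, and C8 (between one benzyloxy group and the ring oxygen) is more accessible than C6 (between two benzyloxy groups), so one equivalent should give the 8-bromide that later blocks C8.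

Step 4
Reactants: 3 3,5,7,3',4'-penta-O-benzyl-(−)-epicatechin
Product: 5 4β-(2-ethoxyethoxy)-3,5,7,3',4'-penta-O-benzylepicatechin (3,4-trans)
Conditions: DDQ (2 equiv), 2-ethoxyethanol, CH2Cl2, rt
Reagents that add atoms: 2-ethoxyethanol, CCOCCO
Why: DDQ benzylic oxidation by hydride abstraction: the flavan-4-yl cation stabilised by ring A is captured by the alcohol on its β face, anti to the axial 3-benzyloxy group, which sets C4 as 3,4-trans.

Step 5
Reactants: 5 4β-(2-ethoxyethoxy)-3,5,7,3',4'-penta-O-benzylepicatechin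
Product: 6 8-iodo-4β-(2-ethoxyethoxy)-3,5,7,3',4'-penta-O-benzylepicatechin (unit 3 electrophile)
Conditions: NIS (1.05 equiv), CH2Cl2, −20 → 0 °C, dark
Reagents that add atoms: N-iodosuccinimide, O=C1CCC(=O)N1I
Why: Electrophilic aromatic iodination under neutral conditions that spare the acid-labile C4 ether; site selectivity follows step 3, and the iodine serves first as a cap against self-condensation and later as the handle for metalation.

Step 6
Reactants: 6 8-iodo-4β-(2-ethoxyethoxy)-penta-O-benzylepicatechin; 4 8-bromo-penta-O-benzylepicatechin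
Product: 7 dimer 3–4, deca-O-benzyl 8-iodoepicatechin-(4β→6)-8-bromoepicatechin
Conditions: 4 (3 equiv, excess recovered), Me3SiOTf (0.2 equiv), 4 Å MS, CH2Cl2, −78 °C, dark; Et3N
Reagents that add atoms: none
Why: Lewis-acid Friedel–Crafts flavanylation with halogen capping: the C4 cation from 6 is attacked on its β face (anti to the 2-aryl and 3-benzyloxy groups, giving 3,4-trans) by C6 of 4, the only free ring A carbon because C8 bears bromine, while the iodine cap and excess 4 hold back self-condensation of 6.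

Step 7
Reactants: 8 (−)-epiafzelechin
Product: 9 5,7,4'-tri-O-benzylepiafzelechin (3-OH free)
Conditions: BnBr (3.3 equiv), K2CO3, DMF, 0 °C → rt, under argon
Reagents that add atoms: benzyl bromide, BrCc1ccccc1
Why: Williamson ether synthesis as in step 1, selective for the three phenols and without effect on C2 or C3.

Step 8
Reactants: 9 5,7,4'-tri-O-benzylepiafzelechin
Product: 10 3,5,7,4'-tetra-O-benzylepiafzelechin
Conditions: NaH, BnBr, Bu4NI (cat.), THF, 0 °C → rt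
Reagents that add atoms: benzyl bromide, BrCc1ccccc1
Why: Williamson ether synthesis on the secondary alkoxide as in step 2, with the configuration retained.

Step 9
Reactants: 10 3,5,7,4'-tetra-O-benzylepiafzelechin
Product: 11 4β-hydroxy-3,5,7,4'-tetra-O-benzylepiafzelechin
Conditions: DDQ (2 equiv), CH2Cl2–H2O, rt
Reagents that add atoms: water, O
Why: DDQ benzylic oxidation in wet solvent: the C4 cation is trapped by water on the β face (3,4-trans carbinol), a stereocentre that step 10 erases.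

Step 10
Reactants: 11 4β-hydroxy-3,5,7,4'-tetra-O-benzylepiafzelechin
Product: 12 3,5,7,4'-tetra-O-benzyl-4-oxoepiafzelechin (2,3-cis dihydrokaempferol tetrabenzyl ether)
Conditions: Pr4N[RuO4] (5 mol %), N-methylmorpholine N-oxide, 4 Å MS, CH2Cl2, rt
Reagents that add atoms: none
Why: Ley–Griffith oxidation: the neutral catalytic perruthenate system turns the benzylic alcohol into the aryl ketone without acid or base, so the epimerisable C3 stereocentre next to the new carbonyl should be retained.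

Step 11
Reactants: 12 3,5,7,4'-tetra-O-benzyl-4-oxoepiafzelechin
Product: 14 3,7,4'-tri-O-benzyl-5-hydroxy-4-oxoepiafzelechin (2,3-cis), via dichloroboron chelate 13 (not isolated)
Conditions: BCl3 (1.1 equiv), CH2Cl2, −78 °C; then sat. aq NaHCO3
Reagents that add atoms: none
Why: Chelation-directed ether cleavage: BCl3 binds the C4 carbonyl and the peri O5, and only that benzyl group leaves (as benzyl chloride) because it gives a six-membered boron chelate of a vinylogous carboxylate, while the low temperature protects the 3-, 7- and 4'-benzyl ethers and C3.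

Step 12
Reactants: 14 3,7,4'-tri-O-benzyl-5-hydroxy-4-oxoepiafzelechin
Product: 15 5-O-allyl-3,7,4'-tri-O-benzyl-4-oxoepiafzelechin (2,3-cis)
Conditions: allyl methyl carbonate (3 equiv), Pd(PPh3)4 (5 mol %), THF, 40 °C
Reagents that add atoms: allyl methyl carbonate, C=CCOC(=O)OC
Why: Tsuji–Trost O-allylation: zerovalent palladium ionises the carbonate, the methoxide released with CO2 deprotonates the most acidic site (the hydrogen-bonded phenol) and the phenoxide captures the π-allyl complex, so no external base that could epimerise C3 or open ring C is needed.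

Step 13
Reactants: 7 dimer 3–4 (8-iodo on unit 3, 8-bromo on unit 4); 15 5-O-allyl-3,7,4'-tri-O-benzyl-4-oxoepiafzelechin
Product: 18 trimer carbinol (C4 of unit 1 bears α-OH plus the β-oriented C8 aryl group of unit 3), via aryllithium 16 (not isolated), via aryl-cerium dichloride 17 (not isolated)
Conditions: 7 (1.3 equiv), n-BuLi (1.3 equiv), THF, −78 °C, 10 min; anhydrous CeCl3 (1.5 equiv), −78 °C; then 15, −78 → −30 °C; aq NH4Cl
Reagents that add atoms: none
Why: Halogen–metal exchange followed by organocerium 1,2-addition: iodine–lithium exchange far outruns bromine–lithium exchange, so only C8 of unit 3 is metalated, and the weakly basic, oxophilic cerium reagent adds to the hindered enolisable ketone on the β face, anti to the 2-aryl and 3-benzyloxy groups, giving a carbinol configuration that step 14 erases.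

Step 14
Reactants: 18 trimer carbinol
Product: 19 5-O-allyl trimer 1–3–4 (unit 1 2,3-cis-3,4-cis, 4α→8 bond)
Conditions: Bu3SnH (5 equiv), CF3CO2H, CH2Cl2, 0 °C
Reagents that add atoms: none
Why: Ionic deoxygenation (SN1 ionisation then hydride transfer): acid ionises the doubly benzylic tertiary alcohol and Bu3SnH delivers hydride to the planar C4 cation from the β face, opposite the α-oriented 2-aryl and 3-benzyloxy groups, so the aryl group of unit 3 ends α and cis to O3.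

Step 15
Reactants: 19 5-O-allyl trimer 1–3–4
Product: 20 trimer 1–3–4 with free O5–H on unit 1
Conditions: Pd(PPh3)4 (5 mol %), morpholine (5 equiv), THF, rt
Reagents that add atoms: none
Why: Tsuji–Trost-type deallylation: zerovalent palladium ionises the aryl allyl ether and morpholine traps the π-allyl fragment; benzyl ethers are inert, and the hindered, electron-rich aryl bromide should not undergo oxidative addition at room temperature.

Step 16
Reactants: 2 5,7,3',4'-tetra-O-benzyl-(−)-epicatechin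
Product: 21 4β-(2-ethoxyethoxy)-5,7,3',4'-tetra-O-benzylepicatechin (3-OH free, 3,4-trans)
Conditions: DDQ (2 equiv), 2-ethoxyethanol, CH2Cl2, rt
Reagents that add atoms: 2-ethoxyethanol, CCOCCO
Why: DDQ benzylic oxidation as in step 4; the free axial 3-OH is tolerated and again directs the alcohol to the β face of the C4 cation.

Step 17
Reactants: 21 4β-(2-ethoxyethoxy)-5,7,3',4'-tetra-O-benzylepicatechin
Product: 22 8-bromo-4β-(2-ethoxyethoxy)-5,7,3',4'-tetra-O-benzylepicatechin (unit 2)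
Conditions: NBS (1.0 equiv), CH2Cl2, −78 → 0 °C
Reagents that add atoms: N-bromosuccinimide, O=C1CCC(=O)N1Br
Why: Electrophilic aromatic bromination with the C8 selectivity of step 3, under neutral conditions that leave the C4 ether intact; it removes the most nucleophilic free carbon of unit 2 before the key step.

Step 18
Reactants: 22 8-bromo-4β-(2-ethoxyethoxy)-tetra-O-benzylepicatechin; 23 dichlorodiisopropylsilane; 20 trimer 1–3–4 with free O5–H
Product: 25 tethered precursor (O5 of unit 1–Si(iPr)2–O3 of unit 2), via chlorosilyl ether 24 (not isolated)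
Conditions: 22 (2 equiv), 23 (6 equiv), imidazole, CH2Cl2, 0 °C → rt; excess 23 removed in high vacuum; then 20 (1 equiv), imidazole, DMAP, DMF, rt → 40 °C
Reagents that add atoms: dichlorodiisopropylsilane 23, CC(C)[Si](Cl)(Cl)C(C)C
Why: Stepwise nucleophilic substitution at silicon (mixed silaketal formation): with 23 in excess, the two isopropyl groups stop the hindered axial 3-OH of 22 after one chloride is displaced, and the remaining Si–Cl bond is then taken by the only free hydroxyl of 20, the O5 phenol, with no stereocentre touched.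

Step 19
Reactants: 25 tethered precursor
Product: 26 silylene-bridged heptadeca-O-benzyl tetramer (new C4(unit 2)–C6(unit 1) bond, cis to O3 of unit 2)
Conditions: 25 added by syringe pump to Me3SiOTf (0.3 equiv), 4 Å MS, CH2Cl2 (final 1 mM), −78 → −40 °C; Et3N
Reagents that add atoms: none
Why: Me3SiOTf silylates and expels the 2-ethoxyethoxy group to leave the flavan-4-yl cation of unit 2, whose charge is shared by O5, O7 and O1 of its ring A; C6 of unit 1 adds to it and loss of H6 restores the arene and returns the acid, which makes this an intramolecular Friedel–Crafts alkylation. The closest known reactions are Lewis-acid condensations of flavan-3-ols joined by a diester tether, including O3-to-O5 tethers that force 4→6 bonding, and silicon-tethered aglycon delivery to 1,2-cis glycosides. The seven-membered ring (Si, O5, C5, C6 of unit 1; C4, C3, O3 of unit 2) closes in the 7-exo-trig mode with respect to the C4=C4a bond of the cation. The new C4 stereocentre is controlled by the resident C3 stereocentre through the tether: the three-atom O–Si–O link can span only a small O3–C3–C4–C6 dihedral angle, so the arene must arrive on the α face that carries O3, against the intrinsic β preference. C6 rather than C8 reacts because C6 is the only C–H ortho to the anchoring O5, C4a being quaternary and C8 out of reach. Intermolecular arylation is held back by pseudo-high dilution and by the bromine caps on C8 of units 2 and 4.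

Step 20
Reactants: 26 silylene-bridged tetramer
Product: 27 heptadeca-O-benzyl dibromo tetramer with free 3-OH (unit 2) and 5-OH (unit 1)
Conditions: Bu4NF (2.5 equiv), AcOH (2.5 equiv), THF, 0 °C → rt
Reagents that add atoms: none
Why: Fluoride-induced desilylation driven by the Si–F bond strength; acetic acid keeps the liberated phenoxide protonated, and benzyl ethers, aryl bromides and all C–C bonds are untouched.

Step 21
Reactants: 27 heptadeca-O-benzyl dibromo tetramer diol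
Product: 28 target CNP0103636.2
Conditions: H2 (1 atm), Pd(OH)2/C, NaOAc (3 equiv), THF–MeOH–H2O, rt
Reagents that add atoms: none
Why: Catalytic hydrogenolysis: the seventeen benzylic C–O bonds and the two aryl C–Br bonds are cleaved over Pd(OH)2/C, acetate takes up the HBr so the acid-labile interflavan bonds are not exposed, and no stereocentre is involved.

Compound list
1 | (−)-epicatechin (2R,3R) | O[C@@H]1Cc2c(O)cc(O)cc2O[C@@H]1c1ccc(O)c(O)c1 | starting material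
2 | 5,7,3',4'-tetra-O-benzyl-(−)-epicatechin | O[C@@H]1Cc2c(OCc9ccccc9)cc(OCc9ccccc9)cc2O[C@@H]1c1ccc(OCc9ccccc9)c(OCc9ccccc9)c1 | intermediate
3 | 3,5,7,3',4'-penta-O-benzyl-(−)-epicatechin | c9ccccc9CO[C@@H]1Cc2c(OCc9ccccc9)cc(OCc9ccccc9)cc2O[C@@H]1c1ccc(OCc9ccccc9)c(OCc9ccccc9)c1 | intermediate
4 | 8-bromo-3,5,7,3',4'-penta-O-benzylepicatechin | c9ccccc9CO[C@@H]1Cc2c(OCc9ccccc9)cc(OCc9ccccc9)c(Br)c2O[C@@H]1c1ccc(OCc9ccccc9)c(OCc9ccccc9)c1 | intermediate
5 | 4β-(2-ethoxyethoxy)-3,5,7,3',4'-penta-O-benzylepicatechin (3,4-trans) | c9ccccc9CO[C@@H]1[C@@H](OCCOCC)c2c(OCc9ccccc9)cc(OCc9ccccc9)cc2O[C@@H]1c1ccc(OCc9ccccc9)c(OCc9ccccc9)c1 | intermediate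
6 | 8-iodo-4β-(2-ethoxyethoxy)-3,5,7,3',4'-penta-O-benzylepicatechin | c9ccccc9CO[C@@H]1[C@@H](OCCOCC)c2c(OCc9ccccc9)cc(OCc9ccccc9)c(I)c2O[C@@H]1c1ccc(OCc9ccccc9)c(OCc9ccccc9)c1 | intermediate
7 | dimer 3–4, deca-O-benzyl 8-iodoepicatechin-(4β→6)-8-bromoepicatechin | Ic3c(OCc9ccccc9)cc(OCc9ccccc9)c4c3O[C@H](c3ccc(OCc9ccccc9)c(OCc9ccccc9)c3)[C@H](OCc9ccccc9)[C@H]4c3c(OCc9ccccc9)c(Br)c4c(c3OCc9ccccc9)C[C@@H](OCc9ccccc9)[C@@H](c3ccc(OCc9ccccc9)c(OCc9ccccc9)c3)O4 | intermediate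
8 | (−)-epiafzelechin (2R,3R) | O[C@@H]1Cc2c(O)cc(O)cc2O[C@@H]1c1ccc(O)cc1 | starting material
9 | 5,7,4'-tri-O-benzylepiafzelechin | O[C@@H]1Cc2c(OCc9ccccc9)cc(OCc9ccccc9)cc2O[C@@H]1c1ccc(OCc9ccccc9)cc1 | intermediate
10 | 3,5,7,4'-tetra-O-benzylepiafzelechin | c9ccccc9CO[C@@H]1Cc2c(OCc9ccccc9)cc(OCc9ccccc9)cc2O[C@@H]1c1ccc(OCc9ccccc9)cc1 | intermediate
11 | 4β-hydroxy-3,5,7,4'-tetra-O-benzylepiafzelechin | c9ccccc9CO[C@@H]1[C@@H](O)c2c(OCc9ccccc9)cc(OCc9ccccc9)cc2O[C@@H]1c1ccc(OCc9ccccc9)cc1 | intermediate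
12 | 3,5,7,4'-tetra-O-benzyl-4-oxoepiafzelechin (2,3-cis) | c9ccccc9CO[C@@H]1C(=O)c2c(OCc9ccccc9)cc(OCc9ccccc9)cc2O[C@@H]1c1ccc(OCc9ccccc9)cc1 | intermediate
13 | O5-dichloroboryl chelate of the 4-ketone | c9ccccc9CO[C@@H]1C(=O)c2c(OB(Cl)Cl)cc(OCc9ccccc9)cc2O[C@@H]1c1ccc(OCc9ccccc9)cc1 | intermediate
14 | 3,7,4'-tri-O-benzyl-5-hydroxy-4-oxoepiafzelechin (2,3-cis) | c9ccccc9CO[C@@H]1C(=O)c2c(O)cc(OCc9ccccc9)cc2O[C@@H]1c1ccc(OCc9ccccc9)cc1 | intermediate
15 | 5-O-allyl-3,7,4'-tri-O-benzyl-4-oxoepiafzelechin (2,3-cis) | c9ccccc9CO[C@@H]1C(=O)c2c(OCC=C)cc(OCc9ccccc9)cc2O[C@@H]1c1ccc(OCc9ccccc9)cc1 | intermediate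
16 | dimer 3–4 lithiated at C8 of unit 3 | [Li]c3c(OCc9ccccc9)cc(OCc9ccccc9)c4c3O[C@H](c3ccc(OCc9ccccc9)c(OCc9ccccc9)c3)[C@H](OCc9ccccc9)[C@H]4c3c(OCc9ccccc9)c(Br)c4c(c3OCc9ccccc9)C[C@@H](OCc9ccccc9)[C@@H](c3ccc(OCc9ccccc9)c(OCc9ccccc9)c3)O4 | intermediate
17 | dimer 3–4 bearing CeCl2 at C8 of unit 3 | Cl[Ce](Cl)c3c(OCc9ccccc9)cc(OCc9ccccc9)c4c3O[C@H](c3ccc(OCc9ccccc9)c(OCc9ccccc9)c3)[C@H](OCc9ccccc9)[C@H]4c3c(OCc9ccccc9)c(Br)c4c(c3OCc9ccccc9)C[C@@H](OCc9ccccc9)[C@@H](c3ccc(OCc9ccccc9)c(OCc9ccccc9)c3)O4 | intermediate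
18 | trimer carbinol (unit 1: 5-O-allyl, C4 with α-OH and β-aryl) | c9ccccc9COc1ccc([C@H]2Oc3cc(OCc9ccccc9)cc(OCC=C)c3[C@](O)(c3c(OCc9ccccc9)cc(OCc9ccccc9)c4c3O[C@H](c3ccc(OCc9ccccc9)c(OCc9ccccc9)c3)[C@H](OCc9ccccc9)[C@H]4c3c(OCc9ccccc9)c(Br)c4c(c3OCc9ccccc9)C[C@@H](OCc9ccccc9)[C@@H](c3ccc(OCc9ccccc9)c(OCc9ccccc9)c3)O4)[C@H]2OCc9ccccc9)cc1 | intermediate
19 | 5-O-allyl trimer 1–3–4 (unit 1 all-cis, 4α→8; unit 3 4β→6; 8-Br on unit 4) | c9ccccc9COc1ccc([C@H]2Oc3cc(OCc9ccccc9)cc(OCC=C)c3[C@@H](c3c(OCc9ccccc9)cc(OCc9ccccc9)c4c3O[C@H](c3ccc(OCc9ccccc9)c(OCc9ccccc9)c3)[C@H](OCc9ccccc9)[C@H]4c3c(OCc9ccccc9)c(Br)c4c(c3OCc9ccccc9)C[C@@H](OCc9ccccc9)[C@@H](c3ccc(OCc9ccccc9)c(OCc9ccccc9)c3)O4)[C@H]2OCc9ccccc9)cc1 | intermediate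
20 | trimer 1–3–4 with free O5–H on unit 1 | c9ccccc9COc1ccc([C@H]2Oc3cc(OCc9ccccc9)cc(O)c3[C@@H](c3c(OCc9ccccc9)cc(OCc9ccccc9)c4c3O[C@H](c3ccc(OCc9ccccc9)c(OCc9ccccc9)c3)[C@H](OCc9ccccc9)[C@H]4c3c(OCc9ccccc9)c(Br)c4c(c3OCc9ccccc9)C[C@@H](OCc9ccccc9)[C@@H](c3ccc(OCc9ccccc9)c(OCc9ccccc9)c3)O4)[C@H]2OCc9ccccc9)cc1 | intermediate
21 | 4β-(2-ethoxyethoxy)-5,7,3',4'-tetra-O-benzylepicatechin (3-OH free) | O[C@@H]1[C@@H](OCCOCC)c2c(OCc9ccccc9)cc(OCc9ccccc9)cc2O[C@@H]1c1ccc(OCc9ccccc9)c(OCc9ccccc9)c1 | intermediate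
22 | 8-bromo-4β-(2-ethoxyethoxy)-5,7,3',4'-tetra-O-benzylepicatechin | O[C@@H]1[C@@H](OCCOCC)c2c(OCc9ccccc9)cc(OCc9ccccc9)c(Br)c2O[C@@H]1c1ccc(OCc9ccccc9)c(OCc9ccccc9)c1 | intermediate
23 | dichlorodiisopropylsilane | CC(C)[Si](Cl)(Cl)C(C)C | starting material
24 | 3-O-(chlorodiisopropylsilyl) ether of 22 | CC(C)[Si](Cl)(C(C)C)O[C@@H]1[C@@H](OCCOCC)c2c(OCc9ccccc9)cc(OCc9ccccc9)c(Br)c2O[C@@H]1c1ccc(OCc9ccccc9)c(OCc9ccccc9)c1 | intermediate
25 | tethered precursor: trimer 1–3–4 joined through O5 of unit 1 and Si(iPr)2 to O3 of 4β-(2-ethoxyethoxy) unit 2 | c9ccccc9COc1ccc([C@H]2Oc3cc(OCc9ccccc9)cc(O[Si](C(C)C)(C(C)C)O[C@H]4[C@@H](c5ccc(OCc9ccccc9)c(OCc9ccccc9)c5)Oc5c(Br)c(OCc9ccccc9)cc(OCc9ccccc9)c5[C@@H]4OCCOCC)c3[C@@H](c3c(OCc9ccccc9)cc(OCc9ccccc9)c4c3O[C@H](c3ccc(OCc9ccccc9)c(OCc9ccccc9)c3)[C@H](OCc9ccccc9)[C@H]4c3c(OCc9ccccc9)c(Br)c4c(c3OCc9ccccc9)C[C@@H](OCc9ccccc9)[C@@H](c3ccc(OCc9ccccc9)c(OCc9ccccc9)c3)O4)[C@H]2OCc9ccccc9)cc1 | intermediate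
26 | silylene-bridged benzylated tetramer (seven-membered ring through O3 of unit 2 and O5 of unit 1) | c9ccccc9COc1ccc([C@H]2Oc3cc(OCc9ccccc9)c([C@@H]4c5c(OCc9ccccc9)cc(OCc9ccccc9)c(Br)c5O[C@H](c5ccc(OCc9ccccc9)c(OCc9ccccc9)c5)[C@@H]4O[Si]6(C(C)C)C(C)C)c(O6)c3[C@@H](c3c(OCc9ccccc9)cc(OCc9ccccc9)c4c3O[C@H](c3ccc(OCc9ccccc9)c(OCc9ccccc9)c3)[C@H](OCc9ccccc9)[C@H]4c3c(OCc9ccccc9)c(Br)c4c(c3OCc9ccccc9)C[C@@H](OCc9ccccc9)[C@@H](c3ccc(OCc9ccccc9)c(OCc9ccccc9)c3)O4)[C@H]2OCc9ccccc9)cc1 | intermediate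
27 | heptadeca-O-benzyl dibromo tetramer, 3-OH (unit 2) and 5-OH (unit 1) free | c9ccccc9COc1ccc([C@H]2Oc3cc(OCc9ccccc9)c([C@@H]4c5c(OCc9ccccc9)cc(OCc9ccccc9)c(Br)c5O[C@H](c5ccc(OCc9ccccc9)c(OCc9ccccc9)c5)[C@@H]4O)c(O)c3[C@@H](c3c(OCc9ccccc9)cc(OCc9ccccc9)c4c3O[C@H](c3ccc(OCc9ccccc9)c(OCc9ccccc9)c3)[C@H](OCc9ccccc9)[C@H]4c3c(OCc9ccccc9)c(Br)c4c(c3OCc9ccccc9)C[C@@H](OCc9ccccc9)[C@@H](c3ccc(OCc9ccccc9)c(OCc9ccccc9)c3)O4)[C@H]2OCc9ccccc9)cc1 | intermediate
28 | CNP0103636.2 | Oc1ccc([C@H]2Oc3cc(O)c([C@@H]4c5c(O)cc(O)cc5O[C@H](c5ccc(O)c(O)c5)[C@@H]4O)c(O)c3[C@@H](c3c(O)cc(O)c4c3O[C@H](c3ccc(O)c(O)c3)[C@H](O)[C@H]4c3c(O)cc4c(c3O)C[C@@H](O)[C@@H](c3ccc(O)c(O)c3)O4)[C@H]2O)cc1 | target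

Total step count: 21. Longest linear sequence: 13 steps (8 → 28 through steps 7–15 and 18–21).

Steps most likely to fail

Step 19. Ring closure at the crowded C6 may be slower than the competing fates of the cation. These are proton loss from C3, intermolecular arylation, acid-induced exchange at the silylene and scission of an interflavan bond.

The fallback sets out from 20 and 3 and rejoins the route at 28. It makes the second 3,4-cis bond as for unit 1, by carbonyl addition and ionic reduction instead of cation capture.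
- The free phenol makes ring A of unit 1 the most activated ring of 20. BnMe3N[ICl2] with CaCO3 in CH2Cl2–MeOH should iodinate it ortho to O5 to give the 6-iodo phenol trimer F1. Any C8 isomer is removed at this stage.
- BnBr and K2CO3 then give the 5-O-benzyl 6-iodo trimer F2.
- In parallel, 3 is taken with DDQ in wet CH2Cl2 to 4β-hydroxy-penta-O-benzylepicatechin F3. Pr4N[RuO4] with N-methylmorpholine N-oxide then gives penta-O-benzyl-4-oxoepicatechin F4.
- Iodine–lithium exchange on F2 (n-BuLi, −78 °C, with the bromide of unit 4 left alone) gives the C6 aryllithium F5. CeCl3 converts it into the C6 aryl-cerium dichloride F6.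
- Addition of F6 to F4 gives the tetramer carbinol F7. Bu3SnH with CF3CO2H delivers hydride to the β face to give the nonadeca-O-benzyl tetramer F8.
- Hydrogenolysis of F8 under the conditions of step 21 gives 28.

Step 13. Steric congestion may stop the addition. The organometallic may instead enolise the ketone, causing C3 epimerisation or opening of ring C. The metal may also migrate from C8 of unit 3 to the brominated C8 of unit 4.

The fallback sets out from 4 and 15 and rejoins at 19. It reverses the order of the two interflavan bond formations, so the carbonyl addition uses a monomeric nucleophile that carries only one halogen.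
- Bromine–lithium exchange on 4 (n-BuLi, THF, −78 °C) gives the monomeric aryllithium F9. CeCl3 gives the monomeric aryl-cerium dichloride F10.
- Addition of F10 to 15 gives the dimer carbinol F11. Bu3SnH with CF3CO2H gives the all-cis dimer 1–3 F12.
- DDQ with 2-ethoxyethanol oxidises the only benzylic CH2 group, C4 of unit 3, to give the 4β-(2-ethoxyethoxy) dimer F13.
- Slow addition of F13 to a large excess of 4 with catalytic Me3SiOTf at −78 °C forms the 4β→6 bond and gives 19.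

Step 6. Acid may cause loss or migration of the iodine. The deactivated, doubly flanked C6 of 4 may also attack so slowly that the electrophile condenses with itself.

The fallback sets out from 6 (with 4) and rejoins at 7. It replaces hard Lewis-acid ionisation of an oxygen leaving group by thiophilic activation of a sulfur one.
- The aluminium thiolate made from AlMe3 and 2-mercaptobenzothiazole exchanges the ether of 6 to give the 4β-(benzothiazol-2-ylthio) 8-iodo flavan F14.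
- AgBF4 in THF–CH2Cl2 at 0 °C, with 2,6-di-tert-butyl-4-methylpyridine to take up the proton, ionises C4 through silver–sulfur affinity in the presence of excess 4 to give 7.

Further compounds
F1 | step 19 | 6-iodo phenol trimer (iodine at C6 of unit 1, O5–H free) | c9ccccc9COc1ccc([C@H]2Oc3cc(OCc9ccccc9)c(I)c(O)c3[C@@H](c3c(OCc9ccccc9)cc(OCc9ccccc9)c4c3O[C@H](c3ccc(OCc9ccccc9)c(OCc9ccccc9)c3)[C@H](OCc9ccccc9)[C@H]4c3c(OCc9ccccc9)c(Br)c4c(c3OCc9ccccc9)C[C@@H](OCc9ccccc9)[C@@H](c3ccc(OCc9ccccc9)c(OCc9ccccc9)c3)O4)[C@H]2OCc9ccccc9)cc1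
F2 | step 19 | 5-O-benzyl 6-iodo trimer | c9ccccc9COc1ccc([C@H]2Oc3cc(OCc9ccccc9)c(I)c(OCc9ccccc9)c3[C@@H](c3c(OCc9ccccc9)cc(OCc9ccccc9)c4c3O[C@H](c3ccc(OCc9ccccc9)c(OCc9ccccc9)c3)[C@H](OCc9ccccc9)[C@H]4c3c(OCc9ccccc9)c(Br)c4c(c3OCc9ccccc9)C[C@@H](OCc9ccccc9)[C@@H](c3ccc(OCc9ccccc9)c(OCc9ccccc9)c3)O4)[C@H]2OCc9ccccc9)cc1
F3 | step 19 | 4β-hydroxy-3,5,7,3',4'-penta-O-benzylepicatechin | c9ccccc9CO[C@@H]1[C@@H](O)c2c(OCc9ccccc9)cc(OCc9ccccc9)cc2O[C@@H]1c1ccc(OCc9ccccc9)c(OCc9ccccc9)c1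
F4 | step 19 | 3,5,7,3',4'-penta-O-benzyl-4-oxoepicatechin (2,3-cis) | c9ccccc9CO[C@@H]1C(=O)c2c(OCc9ccccc9)cc(OCc9ccccc9)cc2O[C@@H]1c1ccc(OCc9ccccc9)c(OCc9ccccc9)c1
F5 | step 19 | trimer lithiated at C6 of unit 1 | c9ccccc9COc1ccc([C@H]2Oc3cc(OCc9ccccc9)c([Li])c(OCc9ccccc9)c3[C@@H](c3c(OCc9ccccc9)cc(OCc9ccccc9)c4c3O[C@H](c3ccc(OCc9ccccc9)c(OCc9ccccc9)c3)[C@H](OCc9ccccc9)[C@H]4c3c(OCc9ccccc9)c(Br)c4c(c3OCc9ccccc9)C[C@@H](OCc9ccccc9)[C@@H](c3ccc(OCc9ccccc9)c(OCc9ccccc9)c3)O4)[C@H]2OCc9ccccc9)cc1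
F6 | step 19 | trimer bearing CeCl2 at C6 of unit 1 | c9ccccc9COc1ccc([C@H]2Oc3cc(OCc9ccccc9)c([Ce](Cl)Cl)c(OCc9ccccc9)c3[C@@H](c3c(OCc9ccccc9)cc(OCc9ccccc9)c4c3O[C@H](c3ccc(OCc9ccccc9)c(OCc9ccccc9)c3)[C@H](OCc9ccccc9)[C@H]4c3c(OCc9ccccc9)c(Br)c4c(c3OCc9ccccc9)C[C@@H](OCc9ccccc9)[C@@H](c3ccc(OCc9ccccc9)c(OCc9ccccc9)c3)O4)[C@H]2OCc9ccccc9)cc1
F7 | step 19 | tetramer carbinol (C4 of unit 2 with α-OH and β-aryl) | c9ccccc9COc1ccc([C@H]2Oc3cc(OCc9ccccc9)c([C@@]4(O)c5c(OCc9ccccc9)cc(OCc9ccccc9)cc5O[C@H](c5ccc(OCc9ccccc9)c(OCc9ccccc9)c5)[C@@H]4OCc9ccccc9)c(OCc9ccccc9)c3[C@@H](c3c(OCc9ccccc9)cc(OCc9ccccc9)c4c3O[C@H](c3ccc(OCc9ccccc9)c(OCc9ccccc9)c3)[C@H](OCc9ccccc9)[C@H]4c3c(OCc9ccccc9)c(Br)c4c(c3OCc9ccccc9)C[C@@H](OCc9ccccc9)[C@@H](c3ccc(OCc9ccccc9)c(OCc9ccccc9)c3)O4)[C@H]2OCc9ccccc9)cc1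
F8 | step 19 | nonadeca-O-benzyl tetramer (8-Br on unit 4) | c9ccccc9COc1ccc([C@H]2Oc3cc(OCc9ccccc9)c([C@@H]4c5c(OCc9ccccc9)cc(OCc9ccccc9)cc5O[C@H](c5ccc(OCc9ccccc9)c(OCc9ccccc9)c5)[C@@H]4OCc9ccccc9)c(OCc9ccccc9)c3[C@@H](c3c(OCc9ccccc9)cc(OCc9ccccc9)c4c3O[C@H](c3ccc(OCc9ccccc9)c(OCc9ccccc9)c3)[C@H](OCc9ccccc9)[C@H]4c3c(OCc9ccccc9)c(Br)c4c(c3OCc9ccccc9)C[C@@H](OCc9ccccc9)[C@@H](c3ccc(OCc9ccccc9)c(OCc9ccccc9)c3)O4)[C@H]2OCc9ccccc9)cc1
F9 | step 13 | 8-lithio-3,5,7,3',4'-penta-O-benzylepicatechin | [Li]c3c(OCc9ccccc9)cc(OCc9ccccc9)c4c3O[C@H](c3ccc(OCc9ccccc9)c(OCc9ccccc9)c3)[C@H](OCc9ccccc9)C4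
F10 | step 13 | 8-(dichloroceryl)-3,5,7,3',4'-penta-O-benzylepicatechin | Cl[Ce](Cl)c3c(OCc9ccccc9)cc(OCc9ccccc9)c4c3O[C@H](c3ccc(OCc9ccccc9)c(OCc9ccccc9)c3)[C@H](OCc9ccccc9)C4
F11 | step 13 | dimer carbinol 1–3 (5-O-allyl, C4 of unit 1 with α-OH and β-aryl) | c9ccccc9COc1ccc([C@H]2Oc3cc(OCc9ccccc9)cc(OCC=C)c3[C@](O)(c3c(OCc9ccccc9)cc(OCc9ccccc9)c4c3O[C@H](c3ccc(OCc9ccccc9)c(OCc9ccccc9)c3)[C@H](OCc9ccccc9)C4)[C@H]2OCc9ccccc9)cc1
F12 | step 13 | all-cis dimer 1–3 (4α→8, 5-O-allyl) | c9ccccc9COc1ccc([C@H]2Oc3cc(OCc9ccccc9)cc(OCC=C)c3[C@@H](c3c(OCc9ccccc9)cc(OCc9ccccc9)c4c3O[C@H](c3ccc(OCc9ccccc9)c(OCc9ccccc9)c3)[C@H](OCc9ccccc9)C4)[C@H]2OCc9ccccc9)cc1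
F13 | step 13 | dimer 1–3 with 4β-(2-ethoxyethoxy) on unit 3 | c9ccccc9COc1ccc([C@H]2Oc3cc(OCc9ccccc9)cc(OCC=C)c3[C@@H](c3c(OCc9ccccc9)cc(OCc9ccccc9)c4c3O[C@H](c3ccc(OCc9ccccc9)c(OCc9ccccc9)c3)[C@H](OCc9ccccc9)[C@H]4OCCOCC)[C@H]2OCc9ccccc9)cc1
F14 | step 6 | 4β-(benzothiazol-2-ylthio)-8-iodo-3,5,7,3',4'-penta-O-benzylepicatechin | c9ccccc9CO[C@@H]1[C@@H](Sc5nc6ccccc6s5)c2c(OCc9ccccc9)cc(OCc9ccccc9)c(I)c2O[C@@H]1c1ccc(OCc9ccccc9)c(OCc9ccccc9)c1
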